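The depside ester is disconnected at the ring B aryl C4–O bond, not at the ring A acyl carbon (ring A: chlorinated salicyloyl ring; ring B: methyl benzoate ring). Ring B C4 lies between the C3 and C5 methyls and para to the C1 CO2Me: its phenol would be a hindered, weak nucleophile, but as an aryl carbon on trivalent iodine it is electron-poor and accepts oxygen readily. In one operation the ring A carboxylate, its own C2 phenol left free, is O-arylated by a ring B aryl(2,4,6-trimethoxyphenyl)iodonium tosylate whose C2 phenol is masked as acetate. The acid derives from atraric acid, the iodonium salt from 2,4,5-trimethylphenol.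

Key step: step 9

Remark: in both rings C1 is the carbon bearing the carboxyl carbon; the target has no stereocentre, and the structures of the target and of both partners of the key step were checked atom by atom and needed no correction.

Step 1
Reactants: 1 atraric acid (methyl 2,4-dihydroxy-3,6-dimethylbenzoate)
Product: 2 methyl 2-hydroxy-4-methoxy-3,6-dimethylbenzoate
Conditions: MeI (1.05 equiv), K2CO3 (1.1 equiv), acetone, reflux
Reagents that add atoms: methyl iodide, CI
Why: Williamson ether synthesis; the C2 hydroxyl is tied up in a hydrogen bond to the ester carbonyl, so one equivalent of MeI should methylate only the free C4 hydroxyl.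

Step 2
Reactants: 2 methyl 2-hydroxy-4-methoxy-3,6-dimethylbenzoate
Product: 3 methyl 5-chloro-2-hydroxy-4-methoxy-3,6-dimethylbenzoate
Conditions: SO2Cl2 (1.05 equiv), CH2Cl2, 0 °C to rt
Reagents that add atoms: sulfuryl chloride, O=S(=O)(Cl)Cl
Why: Electrophilic aromatic chlorination; C5 is the only unsubstituted ring carbon and is para to the C2 hydroxyl and ortho to the C4 methoxy group, so a single equivalent should chlorinate there.

Step 3
Reactants: 3 methyl 5-chloro-2-hydroxy-4-methoxy-3,6-dimethylbenzoate
Product: 4 5-chloro-2-hydroxy-4-methoxy-3,6-dimethylbenzoic acid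
Conditions: KOH (excess), DMSO/H2O, 85 °C; then cold 2 M HCl, 0 °C
Reagents that add atoms: potassium hydroxide, [K+].[OH-]
Why: Saponification of a di-ortho-substituted salicylate; weakly solvated hydroxide in aqueous DMSO should reach the shielded carbonyl, the aryl chloride on the electron-rich phenoxide ring is inert to substitution, and cold acidification guards against decarboxylation.

Step 4
Reactants: 5 2,4,5-trimethylphenol
Product: 6 2-hydroxy-3,5,6-trimethylbenzoic acid
Conditions: anhydrous K2CO3 (3 equiv), CO2 (50 bar), 175 °C, autoclave; then aq. HCl, 0 °C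
Reagents that add atoms: carbon dioxide, O=C=O
Why: Kolbe–Schmitt carboxylation (Marasse variant); the para carbon carries a methyl, so the phenoxide can take up CO2 only at its single free ortho carbon, the same kind of methyl-flanked ortho position that is carboxylated in thymol.

Step 5
Reactants: 6 2-hydroxy-3,5,6-trimethylbenzoic acid
Product: 7 methyl 2-hydroxy-3,5,6-trimethylbenzoate
Conditions: MeI (1.2 equiv), KHCO3 (1.2 equiv), DMF, rt
Reagents that add atoms: methyl iodide, CI
Why: Carboxylate O-alkylation (SN2 at methyl iodide), which is indifferent to the two ortho substituents that would block a Fischer esterification; KHCO3 is too weak to ionise the chelated phenol.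

Step 6
Reactants: 7 methyl 2-hydroxy-3,5,6-trimethylbenzoate
Product: 8 methyl 2-acetoxy-3,5,6-trimethylbenzoate
Conditions: Ac2O, pyridine, DMAP (cat.), 40 °C
Reagents that add atoms: acetic anhydride, CC(=O)OC(C)=O
Why: DMAP-catalysed O-acetylation; the acylpyridinium is reactive enough for the hydrogen-bonded, ortho-flanked phenol, and the acetate shields the oxygen from oxidation and arylation in steps 7 to 9 while lowering the electron density of ring B.

Step 7
Reactants: 8 methyl 2-acetoxy-3,5,6-trimethylbenzoate
Product: 9 methyl 2-acetoxy-4-iodo-3,5,6-trimethylbenzoate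
Conditions: NIS (1.3 equiv), TfOH (1.5 equiv), CH2Cl2, 0 °C to rt
Reagents that add atoms: N-iodosuccinimide, O=C1CCC(=O)N1I
Why: Electrophilic aromatic iodination with acid-activated NIS; C4 is the only ring C–H and is flanked by two activating methyls, while the C1 ester is twisted out of the ring plane by its two ortho neighbours and so deactivates mainly inductively.

Step 8
Reactants: 9 methyl 2-acetoxy-4-iodo-3,5,6-trimethylbenzoate; 10 1,3,5-trimethoxybenzene
Product: 12 [3-acetoxy-4-(methoxycarbonyl)-2,5,6-trimethylphenyl](2,4,6-trimethoxyphenyl)iodonium tosylate, via hydroxy(tosyloxy)iodane 11 (not isolated)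
Conditions: mCPBA (1.1 equiv), TsOH·H2O (1.05 equiv), MeCN, 77 °C; then 10 (1.05 equiv), 77 °C to rt; trituration with Et2O
Reagents that add atoms: p-toluenesulfonic acid monohydrate, Cc1ccc(cc1)S(=O)(=O)O.O (tosylate counter-ion); mCPBA, OOC(=O)c1cccc(Cl)c1 (oxygen on iodine in 11 only)
Why: One-pot diaryliodonium synthesis; the peracid with TsOH oxidises the aryl iodide to the trivalent-iodine hydroxy(tosyloxy)iodane, which the two ortho methyls stabilise, and this electrophile then attacks the very electron-rich 1,3,5-trimethoxybenzene by electrophilic aromatic substitution.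

Step 9
Reactants: 4 5-chloro-2-hydroxy-4-methoxy-3,6-dimethylbenzoic acid; 12 [3-acetoxy-4-(methoxycarbonyl)-2,5,6-trimethylphenyl](2,4,6-trimethoxyphenyl)iodonium tosylate
Product: 15 methyl 2-acetoxy-4-[(5-chloro-2-hydroxy-4-methoxy-3,6-dimethylbenzoyl)oxy]-3,5,6-trimethylbenzoate, via potassium carboxylate 13 (not isolated), via iodonium carboxylate 14 (not isolated)
Conditions: t-BuOK (1.0 equiv), toluene, rt, 30 min; then 12 (1.1 equiv), 100 °C
Reagents that add atoms: potassium tert-butoxide, CC(C)(C)[O-].[K+] (potassium in 13 only)
Why: Potassium carboxylate 13 replaces tosylate on iodine to give the T-shaped trivalent-iodine carboxylate 14, and in a concerted three-membered ligand-coupling transition state the carboxylate oxygen bonds to ring B C4 while iodine is reduced and leaves as 2-iodo-1,3,5-trimethoxybenzene. The closest known reaction type is the metal-free O-arylation of carboxylic acids with diaryliodonium salts that carry a trimethoxyphenyl spectator aryl. No ring is closed and no stereocentre is formed. Two selectivities are needed: transfer of the ring B aryl and not the trimethoxyphenyl group, and arylation of the carboxylate oxygen and not the ring A C2 phenol. The first should follow from the electron-poor ring B aryl (para CO2Me, acetoxy), whose ipso carbon takes up oxygen far more readily than that of the electron-rich trimethoxyphenyl group, helped by the C3 and C5 methyls, which favour the equatorial site from which coupling occurs; neither aryl has an ortho hydrogen, so no aryne path is open. The second should follow from using exactly one equivalent of base, which ionises the carboxylic acid only and leaves the chelated, methyl-flanked phenol protonated, and from forming 13 before 12 is added so that the acetate never meets tert-butoxide.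

Step 10
Reactants: 15 methyl 2-acetoxy-4-[(5-chloro-2-hydroxy-4-methoxy-3,6-dimethylbenzoyl)oxy]-3,5,6-trimethylbenzoate
Product: 16 methyl 4-[(5-chloro-2-hydroxy-4-methoxy-3,6-dimethylbenzoyl)oxy]-2-hydroxy-3,5,6-trimethylbenzoate (target)
Conditions: K2CO3 (1.2 equiv), MeOH/THF, 0 °C; then dilute aq. HCl
Reagents that add atoms: none
Why: Base-mediated transesterification (methanolysis) of an aryl acetate; the small acetyl carbonyl should be cleaved quickly at 0 °C, whereas the depside carbonyl is shielded by the ring A C6 methyl and C2 phenoxide and by the ring B C3 and C5 methyls, and methanol as solvent makes any exchange at the methyl ester degenerate.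

Compound list
1 | atraric acid (methyl 2,4-dihydroxy-3,6-dimethylbenzoate) | COC(=O)c1c(C)cc(O)c(C)c1O | starting material
2 | methyl 2-hydroxy-4-methoxy-3,6-dimethylbenzoate | COC(=O)c1c(C)cc(OC)c(C)c1O | intermediate
3 | methyl 5-chloro-2-hydroxy-4-methoxy-3,6-dimethylbenzoate | COC(=O)c1c(C)c(Cl)c(OC)c(C)c1O | intermediate
4 | 5-chloro-2-hydroxy-4-methoxy-3,6-dimethylbenzoic acid | Cc1c(Cl)c(OC)c(C)c(O)c1C(=O)O | intermediate
5 | 2,4,5-trimethylphenol | Oc1cc(C)c(C)cc1C | starting material
6 | 2-hydroxy-3,5,6-trimethylbenzoic acid | OC(=O)c1c(C)c(C)cc(C)c1O | intermediate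
7 | methyl 2-hydroxy-3,5,6-trimethylbenzoate | COC(=O)c1c(C)c(C)cc(C)c1O | intermediate
8 | methyl 2-acetoxy-3,5,6-trimethylbenzoate | COC(=O)c1c(C)c(C)cc(C)c1OC(C)=O | intermediate
9 | methyl 2-acetoxy-4-iodo-3,5,6-trimethylbenzoate | COC(=O)c1c(C)c(C)c(I)c(C)c1OC(C)=O | intermediate
10 | 1,3,5-trimethoxybenzene | COc1cc(OC)cc(OC)c1 | starting material
11 | methyl 2-acetoxy-4-[hydroxy(tosyloxy)-λ3-iodanyl]-3,5,6-trimethylbenzoate | COC(=O)c1c(C)c(C)c(I(O)OS(=O)(=O)c2ccc(C)cc2)c(C)c1OC(C)=O | intermediate (not isolated)
12 | [3-acetoxy-4-(methoxycarbonyl)-2,5,6-trimethylphenyl](2,4,6-trimethoxyphenyl)iodonium tosylate | COC(=O)c1c(C)c(C)c([I+]c2c(OC)cc(OC)cc2OC)c(C)c1OC(C)=O.Cc1ccc(cc1)S(=O)(=O)[O-] | intermediate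
13 | potassium 5-chloro-2-hydroxy-4-methoxy-3,6-dimethylbenzoate | Cc1c(Cl)c(OC)c(C)c(O)c1C(=O)[O-].[K+] | intermediate (not isolated)
14 | [3-acetoxy-4-(methoxycarbonyl)-2,5,6-trimethylphenyl](2,4,6-trimethoxyphenyl)iodonium 5-chloro-2-hydroxy-4-methoxy-3,6-dimethylbenzoate | COC(=O)c1c(C)c(C)c([I+]c2c(OC)cc(OC)cc2OC)c(C)c1OC(C)=O.Cc1c(Cl)c(OC)c(C)c(O)c1C(=O)[O-] | intermediate (not isolated)
15 | methyl 2-acetoxy-4-[(5-chloro-2-hydroxy-4-methoxy-3,6-dimethylbenzoyl)oxy]-3,5,6-trimethylbenzoate | COC(=O)c1c(C)c(C)c(OC(=O)c2c(C)c(Cl)c(OC)c(C)c2O)c(C)c1OC(C)=O | intermediate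
16 | methyl 4-[(5-chloro-2-hydroxy-4-methoxy-3,6-dimethylbenzoyl)oxy]-2-hydroxy-3,5,6-trimethylbenzoate | COC(=O)c1c(C)c(C)c(OC(=O)c2c(C)c(Cl)c(OC)c(C)c2O)c(C)c1O | target

Total step count: 10. Longest linear sequence: 7 steps (steps 4 to 10, from 2,4,5-trimethylphenol); the ring A branch (steps 1 to 3) joins at step 9.

Steps most likely to fail

Step 9 (key O-arylation). The coupling may transfer the trimethoxyphenyl group in place of ring B, may arylate the phenol oxygen, or the iodane may decompose thermally before the doubly flanked carbon accepts the carboxylate. The fallback makes the ester at the acyl carbon instead and sets out from iodide 9. Miyaura borylation (B2pin2, Pd(OAc)2, SPhos, KOAc, dioxane, 90 °C) should give methyl 2-acetoxy-3,5,6-trimethyl-4-(4,4,5,5-tetramethyl-1,3,2-dioxaborolan-2-yl)benzoate F1. Oxidation with H2O2 and aqueous NaOH in THF, which should also cleave the acetate, should give methyl 2,4-dihydroxy-3,5,6-trimethylbenzoate F2. Its C4 hydroxyl would then be acylated by acid 4 through the mixed trifluoroacetic anhydride (TFAA, toluene, rt), the chelated C2 hydroxyl staying free. This comes back to the route at target 16.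

Step 7 (iodination). Attack at the deactivated C4 may be too slow, and the strong acid may strip the acetate or ionise the hindered ester before iodination is complete. The fallback brings the iodine in through nitrogen and sets out from 8. Nitration (HNO3, Ac2O, 0 °C) should give methyl 2-acetoxy-3,5,6-trimethyl-4-nitrobenzoate F3. Hydrogenation (H2, Pd/C, EtOAc) should give methyl 2-acetoxy-4-amino-3,5,6-trimethylbenzoate F4. Sandmeyer-type diazotisation and iodination (NaNO2, TsOH·H2O, KI, MeCN/H2O, rt) comes back to the route at iodide 9.

Step 4 (carboxylation). Uptake of CO2 at the methyl-flanked ortho carbon may stall, or the acid may lose CO2 again at the reaction temperature. The fallback introduces the carbon at the aldehyde level and sets out from 5. Magnesium-mediated ortho-formylation (MgCl2, Et3N, paraformaldehyde, MeCN, reflux) should give 2-hydroxy-3,5,6-trimethylbenzaldehyde F5. Pinnick oxidation (NaClO2, sulfamic acid, aqueous dioxane, rt) comes back to the route at acid 6.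

Further compounds
F1 | step 9 | methyl 2-acetoxy-3,5,6-trimethyl-4-(4,4,5,5-tetramethyl-1,3,2-dioxaborolan-2-yl)benzoate | COC(=O)c1c(C)c(C)c(B2OC(C)(C)C(C)(C)O2)c(C)c1OC(C)=O
F2 | step 9 | methyl 2,4-dihydroxy-3,5,6-trimethylbenzoate | COC(=O)c1c(C)c(C)c(O)c(C)c1O
F3 | step 7 | methyl 2-acetoxy-3,5,6-trimethyl-4-nitrobenzoate | COC(=O)c1c(C)c(C)c([N+](=O)[O-])c(C)c1OC(C)=O
F4 | step 7 | methyl 2-acetoxy-4-amino-3,5,6-trimethylbenzoate | COC(=O)c1c(C)c(C)c(N)c(C)c1OC(C)=O
F5 | step 4 | 2-hydroxy-3,5,6-trimethylbenzaldehyde | O=Cc1c(C)c(C)cc(C)c1O
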